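**Retrosynthetic overview**
1. Target 25 ⇐ 6β-alcohol 24 (late oxidation to the C6 ketone) ⇐ triol 23 (ring D enol ether by E2 loss of HI) ⇐ allylic alcohol 20 (C7/C8 cis-diol by 6β-OH-directed dihydroxylation) ⇐ hydroxy enone 18 (spiro ring C by iodoetherification of the 9α-OH onto C13 of a 2,5-dihydrofuran).
2. The 9α-OH and the C6 ketone both come from singlet-oxygen (4+2) addition to a ring-B diene (C6=C7–C8=C9) followed by Kornblum–DeLaMare opening. C9–C11 is made by B-alkyl Suzuki–Miyaura coupling of a dienyl triflate with a borane from 3-ethenyl-2,5-dihydrofuran (enyne metathesis).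
3. Decalin enone 10 ⇐ monocyclic hydrazone 7 by closing ring A between C3 and C4: a tertiary C4 radical made by hydrogen atom transfer adds to the C3 aldehyde tosylhydrazone, which is then erased as sulfinate and N2.
4. Enabling feature: C4 of ring A is a gem-dimethyl carbon bonded to the ring-fusion carbon C5, so it is the Markovnikov radical of carvone's isopropenyl group. Its ring neighbour C3 is a bare CH2, reachable from a traceless C=N acceptor, and the quaternary ring-fusion carbon C10 holds the C1–C2–C3 tether trans to C4.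
5. Ring order: ring B is bought as (R)-carvone (C5 is the only purchased stereocentre; C10, C9, C13, C6, C7 and C8 are relayed by substrate control) → ring A (step 5) → ring D (step 7, side chain) → ring C (step 10).

Key step: step 5

Remark: labdane numbering is used throughout (ring A = C1–C5/C10, ring B = C5–C10, ring C = tetrahydrofuran O/C9/C11/C12/C13, ring D = dihydrofuran C13–C16/O; α/β as usual with the C10 methyl β). (R)-Carvone, allyl propargyl ether and all reagents are taken as commercial.

**Route**

Step 1
Reactants: 1 (R)-carvone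
Product: 3 6-methylcarvone (both C6 epimers), via lithium enolate 2 (not isolated)
Conditions: LiN(iPr)2, THF, −78 °C; MeI, −78 to 0 °C
Reagents that add atoms: iodomethane, CI
Why: Kinetic deprotonation at C6 gives the cross-conjugated enolate, whose C-alkylation (enolate alkylation) installs the future C10 methyl, the C6 configuration being irrelevant because this centre is enolised again in step 2.

Step 2
Reactants: 3 6-methylcarvone
Product: 5 (5S,6S)-2,6-dimethyl-5-(prop-1-en-2-yl)-6-(prop-2-yn-1-yl)cyclohex-2-en-1-one, via lithium enolate 4 (not isolated)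
Conditions: LiN(iPr)2, THF/DMPU, −78 °C; propargyl bromide, −78 °C to rt
Reagents that add atoms: propargyl bromide, C#CCBr
Why: In this enolate alkylation the tetrasubstituted enolate is attacked on the face anti to the neighbouring pseudoaxial isopropenyl group, so the C1–C3 arm should enter trans and the methyl end up cis to isopropenyl, which sets the quaternary C10 from the purchased C5 centre.

Step 3
Reactants: 5 propargyl ketone
Product: 6 3-[(1S,6S)-1,3-dimethyl-2-oxo-6-(prop-1-en-2-yl)cyclohex-3-en-1-yl]propanal
Conditions: CpRuCl(dppm) (cat.), iPrOH/H2O, 100 °C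
Reagents that add atoms: water, O
Why: Ruthenium-catalysed anti-Markovnikov hydration of the terminal alkyne (through a vinylidene) should deliver the aldehyde at C3 without touching the isopropenyl group or the hindered enone.

Step 4
Reactants: 6 aldehyde
Product: 7 (E)-N'-{3-[(1S,6S)-1,3-dimethyl-2-oxo-6-(prop-1-en-2-yl)cyclohex-3-en-1-yl]propylidene}-4-methylbenzenesulfonohydrazide
Conditions: TsNHNH2, MeOH, rt
Reagents that add atoms: 4-methylbenzenesulfonohydrazide, Cc1ccc(cc1)S(=O)(=O)NN
Why: Hydrazone formation should be selective for the aldehyde because the ring ketone is conjugated and flanked by a quaternary carbon.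

Step 5
Reactants: 7 tosylhydrazone
Product: 10 decalin enone (4aS,8aS)-2,5,5,8a-tetramethyl-4a,5,6,7,8,8a-hexahydronaphthalen-1(4H)-one, via tosylhydrazide 8 (not isolated), via alkyl diazene 9 (not isolated)
Conditions: Fe(acac)3 (cat.), PhSiH3, EtOH/THF, 60 °C, high dilution; then Et3N, MeOH, 65 °C
Reagents that add atoms: none
Why: Proposed new method: Hydrogen atom transfer from an iron hydride (from Fe(acac)3 and PhSiH3) to the terminal CH2 of the isopropenyl group gives the tertiary C4 radical, which adds to the hydrazone carbon C3; the sulfonyl-stabilised hydrazinyl radical is reduced and protonated to hydrazide 8, and warming with Et3N in MeOH expels p-toluenesulfinate to give monoalkyl diazene 9, which loses N2 and leaves C3 as a CH2 group. The closest known reactions are the iron-hydride-mediated reductive coupling of alkenes with aldehyde-derived sulfonylhydrazones (intermolecular hydromethylation type), the HAT-initiated reductive cyclisation of alkenes onto tethered carbonyl and C=N acceptors, and the sulfinate/N2 loss of N-alkyl-N'-sulfonylhydrazides used in hydrazone reductions; their union as a traceless ring closure is the new element. Ring A is closed in the 6-exo-trig mode (C4 radical onto C3 of the exocyclic C=N) through a chair transition state in which the C5 radical arm and the C10 chain, fixed trans on ring B, are both equatorial, so the trans-decalin should follow. No permanent stereocentre is created: C4 becomes the non-stereogenic gem-dimethyl carbon, the nitrogen-bearing C3 centre is erased, and C5 and C10 are carried unchanged from 7. The step needs HAT to the electron-rich 1,1-disubstituted alkene in preference to the enone, and C–C bond formation faster than reduction of the tertiary radical; the first is secured by the polarity match of the iron hydride and by the fact that the radical could reach the enone carbon C7 only through a four-membered ring, the second by high dilution and the good acceptor character of the sulfonylhydrazone.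

Step 6
Reactants: 10 decalin enone
Product: 12 dienyl triflate (4aS,8aS)-2,5,5,8a-tetramethyl-4a,5,6,7,8,8a-hexahydronaphthalen-1-yl trifluoromethanesulfonate, via potassium dienolate 11 (not isolated)
Conditions: KN(SiMe3)2, THF, −78 to 0 °C; PhNTf2
Reagents that add atoms: N-phenylbis(trifluoromethanesulfonimide), O=S(=O)(N(c1ccccc1)S(=O)(=O)C(F)(F)F)C(F)(F)F
Why: Because C10 is quaternary, base can only remove a γ-hydrogen at C6, and O-sulfonylation of the linear dienolate (enol triflate formation) should fix the C6=C7/C8=C9 diene regiochemically.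

Step 7
Reactants: 13 allyl propargyl ether
Product: 14 3-ethenyl-2,5-dihydrofuran
Conditions: RuCl2(PCy3)2(=CHPh) (first-generation Grubbs catalyst, cat.), ethylene (1 atm), CH2Cl2, rt
Reagents that add atoms: none
Why: Ring-closing enyne metathesis of the 1,6-enyne should give the five-membered ring carrying the 1,3-diene, with ethylene keeping the ruthenium carbene active.

Step 8
Reactants: 12 dienyl triflate; 14 3-ethenyl-2,5-dihydrofuran
Product: 16 diene 15,16-epoxylabda-6,8,13-triene, via alkylborane 15 (not isolated)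
Conditions: 14, 9-borabicyclo[3.3.1]nonane (9-BBN), THF, 0 °C to rt; then 12, Pd(dppf)Cl2 (cat.), AsPh3, Cs2CO3, DMF/THF/H2O, 50 °C
Reagents that add atoms: none
Why: Anti-Markovnikov hydroboration should occur at the monosubstituted vinyl group and spare the trisubstituted ring alkene, and B-alkyl Suzuki–Miyaura coupling with the hindered dienyl triflate (the same triflate type as 2,6,6-trimethylcyclohexenyl triflate) then forms the C9–C11 bond.

Step 9
Reactants: 16 diene
Product: 18 9α-hydroxy-15,16-epoxylabda-7,13-dien-6-one, via endoperoxide 17 (not isolated)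
Conditions: O2, tetraphenylporphyrin (cat.), visible light, CH2Cl2, −30 °C; then Et3N, 0 °C to rt
Reagents that add atoms: dioxygen, O=O
Why: The s-cis diene of ring B should add singlet oxygen in a (4+2) mode on the α-face, opposite the C10 methyl and the axial C4 methyl, and Kornblum–DeLaMare opening (only C6 carries a hydrogen) then gives the C6 ketone and the 9α-tertiary alcohol, which sets C9.

Step 10
Reactants: 18 hydroxy enone
Product: 19 14-iodo-9α,13:15,16-diepoxylabd-7-en-6-one (C13 as in the target; iodine trans to the C13–O bond)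
Conditions: N-iodosuccinimide, NaHCO3, CH2Cl2, 0 °C, dark
Reagents that add atoms: N-iodosuccinimide, O=C1CCC(=O)N1I
Why: In this iodoetherification the 9α-hydroxyl attacks the tertiary C13 of the iodonium ion in a 5-exo mode with anti addition, closing spiro ring C, and the bulkier iodonium-bearing C14 arm is expected to turn toward the flat C8 side and away from the quaternary C10, which gives the C13 configuration of the target.

Step 11
Reactants: 19 iodo spiroether enone
Product: 20 14-iodo-9α,13:15,16-diepoxylabd-7-en-6β-ol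
Conditions: NaBH4, CeCl3·7H2O, MeOH, −40 °C
Reagents that add atoms: none
Why: Luche reduction is 1,2-selective and hydride should arrive from the α-face because the β-face of C6 is screened by the 1,3-diaxial C10 and C4 methyl groups, giving the axial 6β-alcohol.

Step 12
Reactants: 20 allylic alcohol
Product: 22 14-iodo-9α,13:15,16-diepoxylabdane-6β,7β,8β-triol, via osmate ester 21 (not isolated)
Conditions: OsO4 (1 equiv), TMEDA, CH2Cl2, −78 °C; then aq. Na2SO3, THF, 40 °C
Reagents that add atoms: osmium tetroxide, O=[Os](=O)(=O)=O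
Why: Hydrogen-bond-directed dihydroxylation with the OsO4–TMEDA complex should deliver both oxygens syn to the 6β-hydroxyl and anti to the allylic C9–O bond, so C7 and C8 are set together as the 7β,8β-diol with the C8 methyl α.

Step 13
Reactants: 22 iodo triol
Product: 23 9α,13:15,16-diepoxylabd-14-ene-6β,7β,8β-triol
Conditions: KOtBu (excess), THF, 0 °C to rt
Reagents that add atoms: none
Why: In this E2 elimination C13 is quaternary, so the only anti-periplanar hydrogen is on C15 and loss of HI should give the C14=C15 enol ether, strong base being tolerated because no ester or ketone is present at this stage.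

Step 14
Reactants: 23 enol ether triol
Product: 24 7β-acetoxy-9α,13:15,16-diepoxylabd-14-ene-6β,8β-diol
Conditions: Ac2O, pyridine, 0 °C
Reagents that add atoms: acetic anhydride, CC(=O)OC(C)=O
Why: Acylation should be selective for the equatorial secondary 7β-hydroxyl because the 6β-hydroxyl is 1,3-diaxial to two methyl groups and the 8β-hydroxyl is tertiary.

Step 15
Reactants: 24 acetate diol
Product: 25 CNP0284584.1, 7β-acetoxy-8β-hydroxy-9α,13:15,16-diepoxylabd-14-en-6-one
Conditions: Dess–Martin periodinane, NaHCO3, CH2Cl2, 0 °C to rt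
Reagents that add atoms: none
Why: Buffered Dess–Martin oxidation should convert the hindered axial 6β-alcohol into the ketone under non-acidic conditions that spare the enol ether, the tertiary alcohol and the acetate, and C7 is not scrambled because its equatorial 7β-acetoxy group is the favoured epimer.

**Compound list**

1 | (R)-(−)-carvone, (5R)-2-methyl-5-(prop-1-en-2-yl)cyclohex-2-en-1-one | O=C1C(C)=CC[C@@H](C(C)=C)C1 | starting material
2 | lithium enolate of 1 (C1=C6 enolate, cross-conjugated) | [Li+].[O-]C1=C[C@H](C(C)=C)CC=C1C | intermediate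
3 | (5R)-2,6-dimethyl-5-(prop-1-en-2-yl)cyclohex-2-en-1-one (6-methylcarvone, both C6 epimers) | O=C1C(C)=CC[C@@H](C(C)=C)C1C | intermediate
4 | lithium enolate of 3 (tetrasubstituted C1=C6 enolate) | [Li+].[O-]C1=C(C)[C@H](C(C)=C)CC=C1C | intermediate
5 | (5S,6S)-2,6-dimethyl-5-(prop-1-en-2-yl)-6-(prop-2-yn-1-yl)cyclohex-2-en-1-one (propargyl trans, methyl cis to isopropenyl) | O=C1C(C)=CC[C@@H](C(C)=C)[C@]1(C)CC#C | intermediate
6 | 3-[(1S,6S)-1,3-dimethyl-2-oxo-6-(prop-1-en-2-yl)cyclohex-3-en-1-yl]propanal | O=C1C(C)=CC[C@@H](C(C)=C)[C@]1(C)CCC=O | intermediate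
7 | (E)-N'-{3-[(1S,6S)-1,3-dimethyl-2-oxo-6-(prop-1-en-2-yl)cyclohex-3-en-1-yl]propylidene}-4-methylbenzenesulfonohydrazide | O=C1C(C)=CC[C@@H](C(C)=C)[C@]1(C)CC/C=N/NS(=O)(=O)c1ccc(C)cc1 | intermediate
8 | N'-[(4aS,8aS)-1,1,4a,6-tetramethyl-5-oxo-1,2,3,4,4a,5,8,8a-octahydronaphthalen-2-yl]-4-methylbenzenesulfonohydrazide (labdane C3 hydrazide, both C3 epimers) | O=C1C(C)=CC[C@H]2C(C)(C)C(NNS(=O)(=O)c3ccc(C)cc3)CC[C@]12C | intermediate
9 | (4aS,8aS)-6-diazenyl-2,5,5,8a-tetramethyl-4a,5,6,7,8,8a-hexahydronaphthalen-1(4H)-one (monoalkyl diazene at labdane C3, both epimers) | O=C1C(C)=CC[C@H]2C(C)(C)C(N=N)CC[C@]12C | intermediate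
10 | (4aS,8aS)-2,5,5,8a-tetramethyl-4a,5,6,7,8,8a-hexahydronaphthalen-1(4H)-one (trans-decalin enone; C9 ketone, C7=C8) | O=C1C(C)=CC[C@H]2C(C)(C)CCC[C@]12C | intermediate
11 | potassium dienolate of 10 (O–C9=C8, C7=C6) | [K+].[O-]C1=C(C)C=C[C@H]2C(C)(C)CCC[C@]12C | intermediate
12 | (4aS,8aS)-2,5,5,8a-tetramethyl-4a,5,6,7,8,8a-hexahydronaphthalen-1-yl trifluoromethanesulfonate | O=S(=O)(OC1=C(C)C=C[C@H]2C(C)(C)CCC[C@]12C)C(F)(F)F | intermediate
13 | allyl propargyl ether, 3-(prop-2-yn-1-yloxy)prop-1-ene | C#CCOCC=C | starting material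
14 | 3-ethenyl-2,5-dihydrofuran | C=CC1=CCOC1 | intermediate
15 | 9-[2-(2,5-dihydrofuran-3-yl)ethyl]-9-borabicyclo[3.3.1]nonane | C(CC1=CCOC1)B1C2CCCC1CCC2 | intermediate
16 | 3-{2-[(4aS,8aS)-2,5,5,8a-tetramethyl-4a,5,6,7,8,8a-hexahydronaphthalen-1-yl]ethyl}-2,5-dihydrofuran (15,16-epoxylabda-6,8,13-triene) | C1(CCC3=CCOC3)=C(C)C=C[C@H]2C(C)(C)CCC[C@]12C | intermediate
17 | 6α,9α-epidioxy-15,16-epoxylabda-7,13-diene | CC1=C[C@@H]2OO[C@@]1(CCC3=CCOC3)[C@@]4(C)CCCC(C)(C)[C@H]24 | intermediate
18 | 9α-hydroxy-15,16-epoxylabda-7,13-dien-6-one | CC1=CC(=O)[C@H]2C(C)(C)CCC[C@]2(C)[C@@]1(O)CCC3=CCOC3 | intermediate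
19 | 14-iodo-9α,13:15,16-diepoxylabd-7-en-6-one (C13 as in the target, iodine trans to the C13–O bond; 13R,14R by the CIP rules) | CC1=CC(=O)[C@H]2C(C)(C)CCC[C@]2(C)[C@@]14CC[C@@]3([C@H](I)COC3)O4 | intermediate
20 | 14-iodo-9α,13:15,16-diepoxylabd-7-en-6β-ol | CC1=C[C@@H](O)[C@H]2C(C)(C)CCC[C@]2(C)[C@@]14CC[C@@]3([C@H](I)COC3)O4 | intermediate
21 | cyclic 7β,8β-osmate ester of 20 (dioxo-osmium glycolate of hexavalent osmium, TMEDA adduct) | O=[Os]4(=O)O[C@H]1[C@@H](O)[C@H]2C(C)(C)CCC[C@]2(C)[C@@]2(CC[C@@]3([C@H](I)COC3)O2)[C@@]1(C)O4.CN(C)CCN(C)C | intermediate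
22 | 14-iodo-9α,13:15,16-diepoxylabdane-6β,7β,8β-triol | O[C@H]1[C@@H](O)[C@H]2C(C)(C)CCC[C@]2(C)[C@@]2(CC[C@@]3([C@H](I)COC3)O2)[C@@]1(C)O | intermediate
23 | 9α,13:15,16-diepoxylabd-14-ene-6β,7β,8β-triol | O[C@H]1[C@@H](O)[C@H]2C(C)(C)CCC[C@]2(C)[C@@]2(CC[C@@]3(C=COC3)O2)[C@@]1(C)O | intermediate
24 | 7β-acetoxy-9α,13:15,16-diepoxylabd-14-ene-6β,8β-diol | CC(=O)O[C@H]1[C@@H](O)[C@H]2C(C)(C)CCC[C@]2(C)[C@@]2(CC[C@@]3(C=COC3)O2)[C@@]1(C)O | intermediate
25 | CNP0284584.1, (5S,7R,8S,9S,10S,13S)-7β-acetoxy-8β-hydroxy-9α,13:15,16-diepoxylabd-14-en-6-one | CC(=O)O[C@H]1C(=O)[C@H]2C(C)(C)CCC[C@]2(C)[C@@]2(CC[C@@]3(C=COC3)O2)[C@@]1(C)O | target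

**Step count**

Total step count: 15 (14 on the main line plus 1 for the side-chain diene).
Longest linear sequence: 14 steps from (R)-carvone (steps 1–6 and 8–15).

**Steps most likely to fail, with fallbacks**

Step 5 (proposed new method). The tertiary C4 radical may be reduced before it reaches the C=N bond, giving the uncyclised isopropyl compound, or the loss of sulfinate and N2 from the hydrazide may stall. The fallback uses known chemistry and moves the radical acceptor from a C=N bond to an acrylate. It sets out from 3 through enolate 4. Alkylation with methyl 2-(bromomethyl)acrylate (LiN(iPr)2, THF, −78 °C) should give acrylate F1, again with the new arm trans to isopropenyl. The same Fe(acac)3/PhSiH3 conditions in EtOH then effect a 6-endo-trig Giese cyclisation of the C4 radical onto the acrylate CH2 (C3), a well-established HAT radical conjugate addition, to give bicyclic ester F2. LiOH in THF/H2O gives acid F3, and Barton decarboxylation (thiohydroxamate ester, t-BuSH, visible light) removes the C2 carboxyl. The fallback comes back to the route at 10.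

Step 10. Attack of the 9α-hydroxyl on the two faces of the dihydrofuran alkene may be poorly differentiated, so the spiro centre C13 forms as a mixture of epimers. The fallback replaces substrate control by reagent control and sets out from 18. Shi epoxidation (fructose-derived ketone, KHSO5, K2CO3, MeCN/buffer, 0 °C) of the electron-rich side-chain alkene, with the ketone enantiomer chosen so that the epoxide oxygen lies anti to the later C13–O bond, should give epoxide F4. Camphorsulfonic acid (cat.) in CH2Cl2 then opens it in a 5-exo mode at C13 with inversion to give hydroxy spiroether F5. MsCl/Et3N gives mesylate F6 as the latent enol ether. F6 is carried through the Luche reduction of step 11 (allylic alcohol F7) and the directed dihydroxylation of step 12 (osmate ester F8, then triol mesylate F9). E2 elimination of methanesulfonate with KOtBu in DMSO comes back to the route at 23.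

Step 12. The osmium reagent may attack the α-face, or engage the hindered trisubstituted C7=C8 alkene too slowly. The fallback moves the dihydroxylation to the enone oxidation level, where no hydroxyl competes and the allylic C9–O bond with spiro ring C is the only bias, directing the oxidant to the β-face; C6 stays a ketone throughout. It sets out from 19. Catalytic OsO4 with N-methylmorpholine N-oxide and citric acid in tBuOH/H2O should give diol ketone F10. Ac2O/pyridine acetylates the secondary 7β-hydroxyl to give acetate F11, and DBU in toluene at 80 °C eliminates HI. The fallback comes back to the route at 25, so steps 11 and 13–15 are not needed.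

Further compounds
F1 | step 5 | methyl 2-{[(1S,6S)-1,3-dimethyl-2-oxo-6-(prop-1-en-2-yl)cyclohex-3-en-1-yl]methyl}prop-2-enoate | O=C1C(C)=CC[C@@H](C(C)=C)[C@]1(C)CC(=C)C(=O)OC
F2 | step 5 | methyl (4aS,8aS)-4,4,7,8a-tetramethyl-8-oxo-1,2,3,4,4a,5,8,8a-octahydronaphthalene-2-carboxylate (both C2 epimers) | O=C1C(C)=CC[C@H]2C(C)(C)CC(C(=O)OC)C[C@]12C
F3 | step 5 | (4aS,8aS)-4,4,7,8a-tetramethyl-8-oxo-1,2,3,4,4a,5,8,8a-octahydronaphthalene-2-carboxylic acid (both C2 epimers) | O=C1C(C)=CC[C@H]2C(C)(C)CC(C(=O)O)C[C@]12C
F4 | step 10 | 9α-hydroxy-13,14:15,16-diepoxylabd-7-en-6-one (epoxide oxygen anti to the later C13–O bond) | CC1=CC(=O)[C@H]2C(C)(C)CCC[C@]2(C)[C@@]1(O)CC[C@]35COC[C@H]3O5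
F5 | step 10 | 14-hydroxy-9α,13:15,16-diepoxylabd-7-en-6-one (C13 as in the target, 14-OH trans to the C13–O bond) | CC1=CC(=O)[C@H]2C(C)(C)CCC[C@]2(C)[C@@]14CC[C@@]3([C@H](O)COC3)O4
F6 | step 10 | 14-methanesulfonyloxy-9α,13:15,16-diepoxylabd-7-en-6-one | CC1=CC(=O)[C@H]2C(C)(C)CCC[C@]2(C)[C@@]14CC[C@@]3([C@H](OS(C)(=O)=O)COC3)O4
F7 | step 10 | 14-methanesulfonyloxy-9α,13:15,16-diepoxylabd-7-en-6β-ol | CC1=C[C@@H](O)[C@H]2C(C)(C)CCC[C@]2(C)[C@@]14CC[C@@]3([C@H](OS(C)(=O)=O)COC3)O4
F8 | step 10 | cyclic 7β,8β-osmate ester of F7 (TMEDA adduct) | O=[Os]4(=O)O[C@H]1[C@@H](O)[C@H]2C(C)(C)CCC[C@]2(C)[C@@]2(CC[C@@]3([C@H](OS(C)(=O)=O)COC3)O2)[C@@]1(C)O4.CN(C)CCN(C)C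
F9 | step 10 | 14-methanesulfonyloxy-9α,13:15,16-diepoxylabdane-6β,7β,8β-triol | O[C@H]1[C@@H](O)[C@H]2C(C)(C)CCC[C@]2(C)[C@@]2(CC[C@@]3([C@H](OS(C)(=O)=O)COC3)O2)[C@@]1(C)O
F10 | step 12 | 7β,8β-dihydroxy-14-iodo-9α,13:15,16-diepoxylabdan-6-one | O[C@H]1C(=O)[C@H]2C(C)(C)CCC[C@]2(C)[C@@]2(CC[C@@]3([C@H](I)COC3)O2)[C@@]1(C)O
F11 | step 12 | 7β-acetoxy-8β-hydroxy-14-iodo-9α,13:15,16-diepoxylabdan-6-one | CC(=O)O[C@H]1C(=O)[C@H]2C(C)(C)CCC[C@]2(C)[C@@]2(CC[C@@]3([C@H](I)COC3)O2)[C@@]1(C)O
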